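At late times the red and green runs stopped moving, so I started from their last readings and asked what the flask's end state must be.

| flask | substrate | free catalyst | remark | time |
|---|---|---|---|---|
| red | 1.7 M (fed, over 50 s) | 5 mol% | run made earlier |  |
| green | 2.6 M (fed, over 50 s) | 5 mol% | run made earlier |  |
| grey | 1.2 M (fed, over 50 s) | 7.5 mol% | run made earlier |  |
| flask | 1.2 M (fed, over 50 s) | 5 mol% |  | 4.0 min |

| run | time / min | target / % | substrate / % |
|---|---|---|---|
| red | 0.833 | 36.6 | 50.5 |
| red | 1.50 | 53.2 | 28.3 |
| red | 2.50 | 55.5 | 25.8 |
| red | 3.00 | 55.5 | 25.4 |
| red | 4.00 | 55.5 | 25.7 |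
| green | 0.833 | 34.9 | 49.2 |
| green | 1.50 | 49.9 | 27.3 |
| green | 2.50 | 52.2 | 24.3 |
| green | 3.00 | 52.3 | 24.1 |
| green | 4.00 | 52.1 | 23.7 |
| grey | 0.833 | 36.0 | 50.5 |
| grey | 1.50 | 53.0 | 28.4 |
| grey | 2.50 | 54.3 | 25.3 |
| grey | 3.00 | 54.6 | 24.8 |
| grey | 4.00 | 54.7 | 25.0 |

(scatter of a reading: 0.3 percentage points)

- amount of target in percent of the substrate charged, at 25 s, 80 s, 2.5 min and 4.0 min

- the analysis behind the earlier runs scatters by 0.3 percentage points, standard deviation

In red, target over substrate ended at 2.16, and in green at 2.20, although the charges differed. I kept their mean, the end ratio of target to substrate (an apparent equilibrium constant), as 2.18.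

What share of the charge stays outside that pair? The gap was 18.8% in red at 0.0850 M free catalyst and 24.2% in green at 0.130 M. A straight line, which was my own choice, gave 15.8% for the flask at 0.0600 M. Its end was therefore 57.7% target and 26.5% substrate.

How fast did the flask get there? Excess substrate after the feed fell at 3.16 min⁻¹, the mean of red and green, and I assumed the same rate for the flask. Target per substrate used held level in red, 0.739 at the first reading and 0.747 at the last, so I used the flask's end value, 0.785. Letting substrate relax towards its end share of what had been fed, and counting as used what had been fed and was no longer substrate, gave 12.8% target at 25 s, when 50.0% of the charge had gone in, and 53.5% at 80 s. By 2.5 min the excess was 0.134%, so I wrote 57.7% for both later points.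

The forecast gave 13%, 54%, 58.3% and 58.5%, its end above mine, with the remark “this looks like an equilibrium rather than catalyst death”.

The flask gave 13.2%, 54.1%, 57.9% and 58.0%.

    substrate ⇌ target (K = 2.18, k = 0.0351 s⁻¹)
    target + free catalyst ⇌ isomer of the product + free catalyst, rate k2*[free catalyst]*[target] forward; the back reaction follows from the equilibrium constant (K = 0.840, k = 0.436 M⁻¹ s⁻¹)
    isomer of the product + free catalyst ⇌ substrate + free catalyst, rate k3*[free catalyst]*[isomer of the product] forward; the back reaction follows from the equilibrium constant (k = 0.116 M⁻¹ s⁻¹)
    free catalyst → spent catalyst (k = 0.0370 s⁻¹)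

At 4.00 min the flask held 15.4% isomer of the product where I had written a gap. Its target divided by the end ratio gives 26.6% substrate, and it held 26.6%. The end ratio times the last substrate reading of the grey run gives 54.5% target, and its reading was 54.7%.

Readings and results stem from a simulated flask with constants of no real substance; noise was put on by code.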